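The strategy cuts the central CH2–CH2 bond of the ethano bridge between meta-phenylene ring B and phenol ring C. Its two benzylic carbons are alike, so each is traced back to an aryl aldehyde carbon. Low-valent titanium joins these two electrophilic carbons reductively. One operation makes the bridge carbon–carbon bond as a stilbene and closes the 18-membered ring. The precursor is an open-chain dialdehyde that already holds both diaryl ethers (A–O–B, C–O–D), the saturated A–D bridge, the ring A methyl ether and a benzyl ether on the ring C phenol. A single hydrogenation then saturates the stilbene and frees the phenol.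

Key step: step 7

Ring labels: A is the ring bearing OMe (1-CH2CH2, 2-OAr, 3-OMe). B is the meta-phenylene. C is the phenol ring (1-CH2CH2, 3-OAr, 4-OH). D is the para-phenylene.
Structure check: the macrocycle counts 2 (ring A) + O + 3 (ring B) + 2 (bridge) + 3 (ring C) + O + 4 (ring D) + 2 (bridge) = 18 ring atoms, and the target has no stereocentre.
Design remark: the A–D bridge is installed directly at the alkane level, so no C=C has to be reduced while the benzyl ether must survive. Both formyl carbons travel as nitriles and are unmasked together in one operation.
Assumption: the macrocyclic stilbene is drawn as the Z isomer, the geometry that should fit the ring best. Any E isomer would be carried on, because step 8 erases the geometry.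

Step 1
Reactants: 1 2-fluoro-3-methoxybenzaldehyde; 2 3-hydroxybenzonitrile
Product: 3 3-(2-formyl-6-methoxyphenoxy)benzonitrile
Conditions: K2CO3, DMF, 110 °C
Reagents that add atoms: none
Why: Nucleophilic aromatic substitution by addition–elimination, in which the ortho formyl group stabilises the Meisenheimer adduct at C2 of 1, fluoride is the best leaving group for this mechanism and the nitrile is inert to carbonate.

Step 2
Reactants: 3 3-(2-formyl-6-methoxyphenoxy)benzonitrile
Product: 4 3-(2-ethenyl-6-methoxyphenoxy)benzonitrile
Conditions: Ph3PCH3Br, KOtBu, THF, 0 °C to rt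
Reagents that add atoms: methyltriphenylphosphonium bromide, C[P+](c1ccccc1)(c1ccccc1)c1ccccc1.[Br-]
Why: Wittig methylenation, in which the non-stabilised ylide adds to the non-enolisable aldehyde far faster than to the aryl nitrile.

Step 3
Reactants: 5 3,4-dihydroxybenzonitrile
Product: 6 4-(benzyloxy)-3-hydroxybenzonitrile
Conditions: BnBr (1.0 equiv), K2CO3 (1.0 equiv), DMF, 0 °C to rt
Reagents that add atoms: benzyl bromide, BrCc1ccccc1
Why: Regioselective Williamson etherification, since the 4-OH para to the nitrile is the more acidic one, so one equivalent of base should form mainly its phenoxide and leave the 3-OH free.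

Step 4
Reactants: 6 4-(benzyloxy)-3-hydroxybenzonitrile; 7 (4-bromophenyl)boronic acid
Product: 8 4-(benzyloxy)-3-(4-bromophenoxy)benzonitrile
Conditions: Cu(OAc)2 (1 equiv, re-oxidised by air), pyridine, 4 Å MS, CH2Cl2, dry air, rt
Reagents that add atoms: none
Why: Chan–Evans–Lam oxidative C–O coupling, in which the aryl group passes from boron to divalent copper and C–O reductive elimination follows from the oxidised aryl copper phenoxide at room temperature, where the C–Br bond, the nitrile and the benzyl ether are untouched.

Step 5
Reactants: 4 3-(2-ethenyl-6-methoxyphenoxy)benzonitrile; 8 4-(benzyloxy)-3-(4-bromophenoxy)benzonitrile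
Product: 10 seco dinitrile 4-(benzyloxy)-3-(4-{2-[2-(3-cyanophenoxy)-3-methoxyphenyl]ethyl}phenoxy)benzonitrile, via B-alkyl-9-BBN adduct 9 (not isolated)
Conditions: 9-BBN (1.1 equiv), THF, 0 °C to rt; then 8, PdCl2(dppf) (5 mol %), aq K3PO4, DMF, 60 °C
Reagents that add atoms: 9-borabicyclo[3.3.1]nonane, B1C2CCCC1CCC2 (its boryl group is held only in 9; only its hydrogen reaches 10)
Why: Anti-Markovnikov hydroboration followed by B-alkyl Suzuki–Miyaura coupling, in which the bulky borane places boron on the terminal carbon of the styrene and the dppf ligand favours reductive elimination over β-hydride elimination, giving the saturated A–D bridge directly while nitriles and the benzyl ether are spectators.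

Step 6
Reactants: 10 seco dinitrile
Product: 12 seco dialdehyde 4-(benzyloxy)-3-(4-{2-[2-(3-formylphenoxy)-3-methoxyphenyl]ethyl}phenoxy)benzaldehyde, via bis(N-aluminio)aldimine 11 (not isolated)
Conditions: i-Bu2AlH (3 equiv), CH2Cl2, −78 to 0 °C; then 1 M HCl, rt
Reagents that add atoms: water, O; diisobutylaluminium hydride, CC(C)C[AlH]CC(C)C (its aluminium group is held only in 11)
Why: Partial reduction of aryl nitriles with i-Bu2AlH, in which each nitrile takes up one hydride because the N-aluminated aldimine resists further reduction in the cold, and aqueous acid then hydrolyses both aldimines to aldehydes without harming the ethers.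

Step 7
Reactants: 12 seco dialdehyde
Product: 14 benzyl-protected macrocyclic (Z)-stilbene, via titanium pinacolate 13 (not isolated)
Conditions: TiCl4, Zn, pyridine, THF, reflux; then 12 in THF by syringe pump (ca. 20 h, final ca. 1 mM), reflux
Reagents that add atoms: titanium tetrachloride, Cl[Ti](Cl)(Cl)Cl (its titanium, once reduced by Zn, is bound only in 13; no reagent atom stays in 14)
Why: Zinc reduces TiCl4 to low-valent titanium, which passes one electron to each aryl aldehyde; the two ketyl radicals held on the metal combine to the pinacolate 13, and at reflux the strong Ti–O bonds drive out both oxygens to leave the alkene. This is an intramolecular McMurry coupling, a reaction type well established for turning aromatic dialdehydes into macrocyclic stilbenes. The one ring closed is the 18-membered macrocycle, formed end to end by radical–radical union of the ring B and ring C formyl carbons, both of which become ring members. No stereocentre remains, since the two carbinol centres of 13 are erased on deoxygenation, and the alkene geometry is without consequence because step 8 saturates it. The selectivity needed is ring closure over chain growth; it is secured by the very low stationary concentration of 12 under slow addition and by the two bent diaryl ether hinges and the flexible A–D bridge, which let the chain fold until its ends meet. Chemoselectivity should not be at stake, as the non-enolisable aldehydes are the only reducible groups and pyridine tempers the Lewis acidity of the titanium and zinc chlorides toward the benzyl and methyl ethers.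

Step 8
Reactants: 14 benzyl-protected macrocyclic (Z)-stilbene
Product: 15 target macrocycle CNP0309263.0
Conditions: H2 (1 atm), 10% Pd/C, EtOAc–EtOH, rt
Reagents that add atoms: none
Why: Catalytic hydrogenation combined with hydrogenolysis, in which Pd/C saturates the disubstituted stilbene of either geometry and cleaves the benzylic C–O bond, whereas the diaryl ethers and the methyl ether are inert under these conditions.

Compound list
1 | 2-fluoro-3-methoxybenzaldehyde | COc1cccc(C=O)c1F | starting material
2 | 3-hydroxybenzonitrile | N#Cc1cccc(O)c1 | starting material
3 | 3-(2-formyl-6-methoxyphenoxy)benzonitrile (A–B aldehyde) | COc1cccc(C=O)c1Oc1cccc(C#N)c1 | intermediate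
4 | 3-(2-ethenyl-6-methoxyphenoxy)benzonitrile (A–B styrene) | COc1cccc(C=C)c1Oc1cccc(C#N)c1 | intermediate
5 | 3,4-dihydroxybenzonitrile | N#Cc1ccc(O)c(O)c1 | starting material
6 | 4-(benzyloxy)-3-hydroxybenzonitrile | N#Cc1ccc(OCc2ccccc2)c(O)c1 | intermediate
7 | (4-bromophenyl)boronic acid | OB(O)c1ccc(Br)cc1 | starting material
8 | 4-(benzyloxy)-3-(4-bromophenoxy)benzonitrile (C–D bromide) | N#Cc1ccc(OCc2ccccc2)c(Oc2ccc(Br)cc2)c1 | intermediate
9 | 3-{2-[2-(9-borabicyclo[3.3.1]nonan-9-yl)ethyl]-6-methoxyphenoxy}benzonitrile (not isolated) | COc1cccc(CCB2C3CCCC2CCC3)c1Oc1cccc(C#N)c1 | intermediate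
10 | seco dinitrile, 4-(benzyloxy)-3-(4-{2-[2-(3-cyanophenoxy)-3-methoxyphenyl]ethyl}phenoxy)benzonitrile | COc1cccc(CCc2ccc(Oc3cc(C#N)ccc3OCc3ccccc3)cc2)c1Oc1cccc(C#N)c1 | intermediate
11 | bis(N-diisobutylaluminio)aldimine of 12 (not isolated) | COc1cccc(CCc2ccc(Oc3cc(C=N[Al](CC(C)C)CC(C)C)ccc3OCc3ccccc3)cc2)c1Oc1cccc(C=N[Al](CC(C)C)CC(C)C)c1 | intermediate
12 | seco dialdehyde, 4-(benzyloxy)-3-(4-{2-[2-(3-formylphenoxy)-3-methoxyphenyl]ethyl}phenoxy)benzaldehyde | COc1cccc(CCc2ccc(Oc3cc(C=O)ccc3OCc3ccccc3)cc2)c1Oc1cccc(C=O)c1 | intermediate
13 | metal-bound macrocyclic titanium pinacolate, drawn as the simplest 1,3-dioxa-2-titanacyclopentane; relative configuration of the two transient carbinol carbons not defined, both are lost (not isolated) | COc1cccc2c1Oc1cccc(c1)C1O[Ti]OC1c1ccc(OCc3ccccc3)c(c1)Oc1ccc(cc1)CC2 | intermediate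
14 | benzyl-protected macrocyclic (Z)-stilbene, 18-membered ring, Z C=C between rings B and C | COc1cccc2c1Oc1cccc(c1)/C=C\c1ccc(OCc3ccccc3)c(c1)Oc1ccc(cc1)CC2 | intermediate
15 | CNP0309263.0, 18-membered bis(bibenzyl) diether with OMe on ring A and free OH on ring C | COc1cccc2c1Oc1cccc(c1)CCc1ccc(O)c(c1)Oc1ccc(cc1)CC2 | target

Total step count: 8
Longest linear sequence: 6 steps (1 → 3 → 4 → 10 → 12 → 14 → 15; the branch 5 → 6 → 8 → 10 is equally long)

Steps most likely to fail

1. Step 7.
- **Risk:** Ends of different chains may couple faster than the two ends of one chain, which gives oligomers. The reaction may also stall at the pinacol stage or reduce the aldehydes to benzylic alcohols. Premature loss of the benzyl group on the metal would be harmless, since step 8 removes it anyway.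
- **Fallback:** It sets out from 12. Double Wittig methylenation (Ph3PCH3Br, KOtBu, THF) should give the divinyl compound F1. Ring-closing metathesis with the second-generation Grubbs catalyst in dilute toluene at 80 °C, with ethene swept out, joins the same two former formyl carbons. It comes back to the route at 14.
- **Why it differs:** Metathesis is reversible, so oligomers can be funnelled back to the ring, which the irreversible reductive coupling cannot do.

2. Step 4.
- **Risk:** Aryl transfer to the cyano-deactivated, ortho-substituted phenoxide on copper may be slow. Meanwhile the boronic acid is used up by protodeboronation and oxidation.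
- **Fallback:** It sets out from 6 and uses metal-free O-arylation with bis(4-bromophenyl)iodonium triflate (KOtBu, THF, 40 °C). The phenoxide binds to trivalent iodine and ligand coupling delivers the 4-bromophenyl group. It comes back to the route directly at 8 and makes no compound outside the list (F0).

3. Step 5.
- **Risk:** Hydroboration of the ortho-substituted styrene may be incomplete. The alkyl group may also be lost by protodeboronation or by β-hydride elimination at palladium.
- **Fallback:** It sets out from 4 and 8. A Heck reaction (Pd(OAc)2, P(o-tol)3, NaOAc, DMF, 110 °C) should give the (E)-stilbene dinitrile F2. Diimide generated from TsNHNH2 and NaOAc in refluxing THF–water then saturates the alkene without touching the benzyl ether or the nitriles. It comes back to the route at 10.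

Further compounds
F1 | step 7 | divinyl compound, 1-(benzyloxy)-4-ethenyl-2-(4-{2-[2-(3-ethenylphenoxy)-3-methoxyphenyl]ethyl}phenoxy)benzene | COc1cccc(CCc2ccc(Oc3cc(C=C)ccc3OCc3ccccc3)cc2)c1Oc1cccc(C=C)c1
F0 | step 4 | none | none
F2 | step 5 | (E)-stilbene dinitrile, 4-(benzyloxy)-3-(4-{(E)-2-[2-(3-cyanophenoxy)-3-methoxyphenyl]ethenyl}phenoxy)benzonitrile | COc1cccc(/C=C/c2ccc(Oc3cc(C#N)ccc3OCc3ccccc3)cc2)c1Oc1cccc(C#N)c1
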